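**Plan**

1. Retrosynthetic cuts, in order: the sulfate O–H (cation exchange) and the C2=C3 unsaturation (dehydrogenation), back to a 2,3-trans flavanon-3-yl sulfate; then the O1–C2 bond, which unfolds ring C into a 1,2-cyclic sulfate on C2/C3 beside a masked ortho phenol; then the two C–O bonds at C2/C3 (syn-dihydroxylation of an E-chalcone); then the Cα–Cβ bond (aldol, elimination) to a bis-silylated 2',6'-dihydroxy-4'-methoxyacetophenone and O-silyl isovanillin.
2. Enabling feature: C2 and C3 of the pyranone ring C carry vicinal C–O bonds (C2–O1 to ring A, C3–O–SO3H), the imprint of an aryl oxygen opening a 1,2-cyclic sulfate. The 4'-OMe of ring B is para to C2 and loosens that benzylic C–O bond. The ring A precursor has two equivalent oxygens ortho to the acyl carbon, so either one closes to the same product.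
3. Forward order: rings A and B are bought and joined by the aldol C–C bond; a temporary 1,3,2-dioxathiolane is built on the C2–C3 unit; ring C closes in the key step as that ring opens, the leaving group staying as the 3-sulfate; ring C is then dehydrogenated to the 4H-chromen-4-one and the counter-ion changed to H+.
4. Stereochemistry: the target has no stereocentre. The transient C2/C3 centres arise as racemates (syn-dihydroxylation of the E-alkene, inversion at C2 on ring closure) and are erased by the dehydrogenation.

Key step: step 9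

Remark: the target SMILES contains no stereocentre and no stereogenic axis, so it is one achiral compound; all chiral intermediates are racemates, drawn and named as one enantiomer. TBSO = tert-butyldimethylsilyloxy.

**Route**

Step 1
Reactants: 1 2',4',6'-trihydroxyacetophenone (phloracetophenone)
Product: 2 2',6'-dihydroxy-4'-methoxyacetophenone
Conditions: Me2SO4 (1.0 equiv), K2CO3 (1.0 equiv), acetone, reflux
Reagents that add atoms: dimethyl sulfate, COS(=O)(=O)OC
Why: Williamson-type O-methylation; the 4-OH is para to the acyl group and not hydrogen-bonded to the carbonyl, so it is the most acidic and most accessible phenol and one equivalent of dimethyl sulfate should methylate it first.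

Step 2
Reactants: 2 2',6'-dihydroxy-4'-methoxyacetophenone
Product: 3 1-[2,6-bis(TBSO)-4-methoxyphenyl]ethanone
Conditions: TBSOTf (2.4 equiv), 2,6-lutidine (3 equiv), CH2Cl2, 0 °C to rt
Reagents that add atoms: tert-butyldimethylsilyl triflate, CC(C)(C)[Si](C)(C)OS(=O)(=O)C(F)(F)F
Why: Silyl triflate silylation; TBSOTf is electrophilic enough for both hydrogen-bonded, hindered ortho phenols, while 2,6-lutidine is too weak and hindered to enolise the methyl ketone.

Step 3
Reactants: 4 isovanillin (3-hydroxy-4-methoxybenzaldehyde)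
Product: 5 3-(TBSO)-4-methoxybenzaldehyde
Conditions: TBSCl (1.2 equiv), imidazole (2 equiv), DMF, rt
Reagents that add atoms: tert-butyldimethylsilyl chloride, CC(C)(C)[Si](C)(C)Cl
Why: Standard imidazole-mediated silylation of a phenol, which leaves the aldehyde untouched.

Step 4
Reactants: 3 1-[2,6-bis(TBSO)-4-methoxyphenyl]ethanone; 5 3-(TBSO)-4-methoxybenzaldehyde
Product: 6 rac-1-[2,6-bis(TBSO)-4-methoxyphenyl]-3-hydroxy-3-[3-(TBSO)-4-methoxyphenyl]propan-1-one
Conditions: LDA (1.05 equiv), THF, −78 °C; then 5, −78 °C; AcOH quench at −78 °C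
Reagents that add atoms: none
Why: Directed aldol addition of the kinetic lithium enolate of the methyl ketone (its only enolisable position) to a non-enolisable aldehyde; the amide base at low temperature spares the aryl silyl ethers that hydroxide would remove, and the new carbinol centre forms as a racemate that is destroyed in step 5.

Step 5
Reactants: 6 rac-aldol adduct
Product: 8 (E)-1-[2,6-bis(TBSO)-4-methoxyphenyl]-3-[3-(TBSO)-4-methoxyphenyl]prop-2-en-1-one, via β-mesylate 7 (not isolated)
Conditions: MsCl (1.5 equiv), Et3N (4 equiv), CH2Cl2, 0 °C to rt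
Reagents that add atoms: none
Why: Mesylation of the β-hydroxyl followed by E1cB elimination through the ketone enolate should give the conjugated, thermodynamically preferred E-enone.

Step 6
Reactants: 8 tris-TBS (E)-chalcone
Product: 9 rac-(2S,3R)-1-[2,6-bis(TBSO)-4-methoxyphenyl]-2,3-dihydroxy-3-[3-(TBSO)-4-methoxyphenyl]propan-1-one (syn diol)
Conditions: OsO4 (2 mol%), NMO (1.5 equiv), citric acid (1 equiv), t-BuOH/H2O, rt
Reagents that add atoms: osmium tetroxide (catalytic oxygen carrier), O=[Os](=O)(=O)=O; N-methylmorpholine N-oxide, C[N+]1([O-])CCOCC1; water, O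
Why: Upjohn dihydroxylation; the suprafacial [3+2] addition of OsO4 to the E-alkene puts both oxygens on one face and so sets the syn (threo) relation of C2/C3 as a racemate (no chiral ligand), with citric acid keeping the catalytic cycle turning for the electron-poor enone.

Step 7
Reactants: 9 rac-syn diol
Product: 10 rac-trans-(4S,5R)-4-[2,6-bis(TBSO)-4-methoxybenzoyl]-5-[3-(TBSO)-4-methoxyphenyl]-1,3,2-dioxathiolane 2-oxide (both epimers at sulfur)
Conditions: SOCl2 (1.3 equiv), Et3N (3 equiv), CH2Cl2, 0 °C
Reagents that add atoms: thionyl chloride, O=S(Cl)Cl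
Why: Cyclic sulfite formation from a 1,2-diol; both carbinol configurations are retained, so the ring is 4,5-trans, and the mild amine base avoids retro-aldol cleavage of the β-hydroxy ketone.

Step 8
Reactants: 10 rac-trans cyclic sulfite
Product: 11 rac-trans-(4S,5R)-4-[2,6-bis(TBSO)-4-methoxybenzoyl]-5-[3-(TBSO)-4-methoxyphenyl]-1,3,2-dioxathiolane 2,2-dioxide
Conditions: RuCl3·xH2O (0.5 mol%), NaIO4 (1.3 equiv), MeCN/EtOAc/H2O, 0 °C, 10–15 min; cold filtration through a short silica plug, used at once
Reagents that add atoms: sodium periodate, [Na+].[O-]I(=O)(=O)=O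
Why: Sharpless-type oxidation of a cyclic sulfite by catalytic RuO4 regenerated from periodate is fast at 0 °C and does not touch the carbon stereocentres; the short contact time and cold, chromatography-free work-up respect the electron-rich arenes and the labile p-methoxybenzylic C–O bond.

Step 9
Reactants: 11 rac-trans cyclic sulfate
Product: 13 tetrabutylammonium rac-(2S,3S)-5-hydroxy-2-(3-hydroxy-4-methoxyphenyl)-7-methoxy-4-oxochroman-3-yl sulfate (2,3-trans), via triphenol cyclic sulfate 12 (not isolated)
Conditions: TBAF (3.3 equiv) premixed with AcOH (3.5 equiv), THF (0.02 M), −20 to 0 °C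
Reagents that add atoms: tetrabutylammonium fluoride, CCCC[N+](CCCC)(CCCC)CCCC.[F-]
Why: Proposed new method: fluoride strips the three aryl silyl ethers and a freed ortho phenol(ate) of 12 attacks the benzylic carbon of the dioxathiolane 2,2-dioxide from the rear, so that O1–C2 forms as the benzylic C–O bond breaks and the departing oxygen stays on C3 as the sulfate monoester anion; the closest known reactions are nucleophilic openings of 1,2-cyclic sulfates (whose monoester is normally hydrolysed away) and the deprotective ring closure of 2'-O-protected chalcone epoxides at the β-carbon to trans-dihydroflavonols. Ring C closes 6-exo-tet in the strict sense (the leaving oxygen lies outside the new ring), which corresponds to the 6-endo mode of epoxide openings because both dioxathiolane carbons become ring members. C2 is formed with inversion, which together with the syn-diol origin of 11 gives the 2,3-trans racemate, while C3 is untouched; both centres are erased in step 10, so neither this outcome nor any epimerisation matters. The selectivity needed is attack at the benzylic carbon (six-membered ring) over 5-exo attack at the carbonyl-flanked carbon (coumaranone); it is secured by the 4'-methoxy group para to the benzylic carbon, which lends the loose SN2 transition state cation character, by the weakly acidic buffered medium, and by the second ortho hydroxyl, which hydrogen-bonds the carbonyl and holds it in the plane of ring A. Should the acidic C3–H be removed first, E1cB opening to the α-sulfooxy-2'-hydroxychalcone and 6-endo-trig oxa-Michael closure lead to the same product. Because ring A carries two equivalent ortho oxygens either one closes to the same compound, and the sulfate sits on O3 by construction, so O3 never has to be told apart from the 5- and 3'-hydroxyls.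

Step 10
Reactants: 13 rac-trans flavanon-3-yl sulfate tetrabutylammonium salt
Product: 15 tetrabutylammonium 5-hydroxy-2-(3-hydroxy-4-methoxyphenyl)-7-methoxy-4-oxo-4H-chromen-3-yl sulfate (ombuin 3-O-sulfate Bu4N salt), via 3-iodoflavanone sulfate 14 (not isolated)
Conditions: I2 (1.2 equiv), pyridine, 90 °C; evaporation, aq Na2S2O3, ion-pair extraction into CH2Cl2
Reagents that add atoms: none
Why: Iodine–pyridine dehydrogenation of a flavanone, as practised on 5,3'-dihydroxy-4'-methoxyflavanones: axial iodination of the C3 enol and anti elimination of HI across C2–C3, in a basic medium that keeps the sulfate monoester as its stable anion.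

Step 11
Reactants: 15 ombuin 3-O-sulfate Bu4N salt
Product: 16 ombuin 3-O-sulfate potassium salt
Conditions: KOAc (excess), MeOH, rt, collect precipitate; Sephadex LH-20 (MeOH/H2O)
Reagents that add atoms: potassium acetate, [K+].CC(=O)[O-]
Why: Salt metathesis; potassium salts of flavonoid sulfates are poorly soluble in methanol and should precipitate, leaving tetrabutylammonium acetate in solution.

Step 12
Reactants: 16 ombuin 3-O-sulfate potassium salt
Product: 17 ombuin 3-O-sulfate (free hydrogen sulfate)
Conditions: Dowex 50W-X8 (H+ form), H2O/MeOH, 0–4 °C; immediate freeze-drying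
Reagents that add atoms: none
Why: Cation exchange on a sulfonic acid resin replaces K+ by H+; working cold and freeze-drying at once should limit the acid-catalysed hydrolysis to which the free hydrogen sulfate is prone.

**Compound list**

1 | 2',4',6'-trihydroxyacetophenone | CC(=O)c1c(O)cc(O)cc1O | starting material
2 | 2',6'-dihydroxy-4'-methoxyacetophenone | CC(=O)c1c(O)cc(OC)cc1O | intermediate
3 | 1-[2,6-bis(TBSO)-4-methoxyphenyl]ethanone | CC(=O)c1c(O[Si](C)(C)C(C)(C)C)cc(OC)cc1O[Si](C)(C)C(C)(C)C | intermediate
4 | isovanillin | O=Cc1ccc(OC)c(O)c1 | starting material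
5 | 3-(TBSO)-4-methoxybenzaldehyde | O=Cc1ccc(OC)c(O[Si](C)(C)C(C)(C)C)c1 | intermediate
6 | rac-1-[2,6-bis(TBSO)-4-methoxyphenyl]-3-hydroxy-3-[3-(TBSO)-4-methoxyphenyl]propan-1-one | O=C(CC(O)c1ccc(OC)c(O[Si](C)(C)C(C)(C)C)c1)c1c(O[Si](C)(C)C(C)(C)C)cc(OC)cc1O[Si](C)(C)C(C)(C)C | intermediate
7 | 3-O-methanesulfonate of 6 | O=C(CC(OS(C)(=O)=O)c1ccc(OC)c(O[Si](C)(C)C(C)(C)C)c1)c1c(O[Si](C)(C)C(C)(C)C)cc(OC)cc1O[Si](C)(C)C(C)(C)C | intermediate (not isolated)
8 | (E)-1-[2,6-bis(TBSO)-4-methoxyphenyl]-3-[3-(TBSO)-4-methoxyphenyl]prop-2-en-1-one | O=C(/C=C/c1ccc(OC)c(O[Si](C)(C)C(C)(C)C)c1)c1c(O[Si](C)(C)C(C)(C)C)cc(OC)cc1O[Si](C)(C)C(C)(C)C | intermediate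
9 | rac-(2S,3R)-1-[2,6-bis(TBSO)-4-methoxyphenyl]-2,3-dihydroxy-3-[3-(TBSO)-4-methoxyphenyl]propan-1-one (syn diol) | O=C([C@@H](O)[C@H](O)c1ccc(OC)c(O[Si](C)(C)C(C)(C)C)c1)c1c(O[Si](C)(C)C(C)(C)C)cc(OC)cc1O[Si](C)(C)C(C)(C)C | intermediate
10 | rac-trans-(4S,5R)-4-[2,6-bis(TBSO)-4-methoxybenzoyl]-5-[3-(TBSO)-4-methoxyphenyl]-1,3,2-dioxathiolane 2-oxide, epimers at sulfur | O=C([C@H]1OS(=O)O[C@@H]1c1ccc(OC)c(O[Si](C)(C)C(C)(C)C)c1)c1c(O[Si](C)(C)C(C)(C)C)cc(OC)cc1O[Si](C)(C)C(C)(C)C | intermediate
11 | rac-trans-(4S,5R)-4-[2,6-bis(TBSO)-4-methoxybenzoyl]-5-[3-(TBSO)-4-methoxyphenyl]-1,3,2-dioxathiolane 2,2-dioxide | O=C([C@H]1OS(=O)(=O)O[C@@H]1c1ccc(OC)c(O[Si](C)(C)C(C)(C)C)c1)c1c(O[Si](C)(C)C(C)(C)C)cc(OC)cc1O[Si](C)(C)C(C)(C)C | intermediate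
12 | rac-trans-(4S,5R)-4-(2,6-dihydroxy-4-methoxybenzoyl)-5-(3-hydroxy-4-methoxyphenyl)-1,3,2-dioxathiolane 2,2-dioxide (drawn fully desilylated) | O=C([C@H]1OS(=O)(=O)O[C@@H]1c1ccc(OC)c(O)c1)c1c(O)cc(OC)cc1O | intermediate (not isolated)
13 | tetrabutylammonium rac-(2S,3S)-5-hydroxy-2-(3-hydroxy-4-methoxyphenyl)-7-methoxy-4-oxochroman-3-yl sulfate (2,3-trans) | CCCC[N+](CCCC)(CCCC)CCCC.COc1cc(O)c2C(=O)[C@@H](OS(=O)(=O)[O-])[C@H](c3ccc(OC)c(O)c3)Oc2c1 | intermediate
14 | tetrabutylammonium rac-3-iodo-5-hydroxy-2-(3-hydroxy-4-methoxyphenyl)-7-methoxy-4-oxochroman-3-yl sulfate (iodine axial, anti to H-2) | CCCC[N+](CCCC)(CCCC)CCCC.COc1cc(O)c2C(=O)[C@@](I)(OS(=O)(=O)[O-])[C@H](c3ccc(OC)c(O)c3)Oc2c1 | intermediate (not isolated)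
15 | tetrabutylammonium 5-hydroxy-2-(3-hydroxy-4-methoxyphenyl)-7-methoxy-4-oxo-4H-chromen-3-yl sulfate | CCCC[N+](CCCC)(CCCC)CCCC.COc1cc(O)c2c(=O)c(OS(=O)(=O)[O-])c(-c3ccc(OC)c(O)c3)oc2c1 | intermediate
16 | ombuin 3-O-sulfate potassium salt | COc1cc(O)c2c(=O)c(OS(=O)(=O)[O-])c(-c3ccc(OC)c(O)c3)oc2c1.[K+] | intermediate
17 | ombuin 3-O-sulfate (5-hydroxy-2-(3-hydroxy-4-methoxyphenyl)-7-methoxy-4-oxo-4H-chromen-3-yl hydrogen sulfate) | COc1cc(O)c2c(=O)c(OS(=O)(=O)O)c(-c3ccc(OC)c(O)c3)oc2c1 | target

**Step count**

Total: 12 steps. Longest linear sequence: 11 steps (steps 1, 2 and 4–12, from 1 to 17); step 3 is a one-step side branch.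

**Steps most likely to fail, with fallbacks**

1. Step 9 (proposed new method). The ring closure may take the wrong course: 5-exo attack at the carbonyl-flanked carbon, opening of the cyclic sulfate by external fluoride or acetate, or solvolysis of the benzylic C–O bond before the phenol arrives. The fallback uses known chemistry, sets out from chalcone 8 and installs the sulfate last.
   - Epoxidation of 8 with dimethyldioxirane (acetone/CH2Cl2, 0 °C to rt) should give the rac-trans-(2S,3R) tris-TBS chalcone epoxide F1.
   - Buffered TBAF desilylation of F1 triggers the established β-carbon ring closure of 2'-hydroxychalcone epoxides and should give rac-trans-3,5,3'-trihydroxy-7,4'-dimethoxyflavanone F2.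
   - Iodine and potassium acetate in hot acetic acid should dehydrogenate F2 to ombuin F3.
   - Carbodiimide-mediated sulfation of F3 with tetrabutylammonium hydrogen sulfate (DCC, pyridine), the established way to flavonol 3-sulfates, should give 15, where the route is rejoined. The hydrogen-bonded 5-OH does not react under these conditions and the 3'-OH beside the 4'-methoxy group is expected to be the slower phenol; a minor 3'-sulfate could be removed with aryl sulfatase, which spares 3-sulfates.

2. Step 10. Enolisation toward C3 may be slowed by the α-sulfooxy group, so that iodination of ring A, retro-oxa-Michael ring opening or loss of the sulfate in hot pyridine compete. The fallback sets out from 13 and replaces ionic C3 chemistry by radical chemistry at C2.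
   - Acetylation of 13 (Ac2O, pyridine, cat. DMAP) should give the 5,3'-di-O-acetyl flavanon-3-yl sulfate Bu4N salt F4.
   - NBS with catalytic benzoyl peroxide in refluxing PhCF3 brominates the benzylic C2 (the classical dehydrogenation of flavanone acetates) to the 2-bromo intermediate F5, which is not isolated and loses HBr to the 5,3'-di-O-acetyl ombuin 3-O-sulfate Bu4N salt F6.
   - Methanolic ammonia at 0 °C removes the two aryl acetates without touching the sulfate and returns to 15.

3. Step 8. RuO4 may over-oxidise the electron-rich arenes, or the p-methoxybenzylic C–O bond of the cyclic sulfate may be hydrolysed in the aqueous two-phase medium before isolation. The fallback sets out from diol 9 and avoids both oxidant and water. Direct S(VI) transfer with 1,1'-sulfonyldiimidazole onto the lithium dialkoxide (LiHMDS, THF, −78 °C), a known one-step preparation of cyclic sulfates from 1,2-diols, should give 11 without passing through 10. The cold THF solution would be taken straight into step 9. This detour makes no new compound (F0).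

**Further compounds**

F1 | step 9 | rac-trans-(2S,3R)-2-[2,6-bis(TBSO)-4-methoxybenzoyl]-3-[3-(TBSO)-4-methoxyphenyl]oxirane | O=C([C@H]1O[C@@H]1c1ccc(OC)c(O[Si](C)(C)C(C)(C)C)c1)c1c(O[Si](C)(C)C(C)(C)C)cc(OC)cc1O[Si](C)(C)C(C)(C)C
F2 | step 9 | rac-(2S,3S)-3,5,3'-trihydroxy-7,4'-dimethoxyflavanone (trans) | COc1cc(O)c2C(=O)[C@@H](O)[C@H](c3ccc(OC)c(O)c3)Oc2c1
F3 | step 9 | ombuin (3,5,3'-trihydroxy-7,4'-dimethoxyflavone) | COc1cc(O)c2c(=O)c(O)c(-c3ccc(OC)c(O)c3)oc2c1
F4 | step 10 | tetrabutylammonium rac-(2S,3S)-5-acetoxy-2-(3-acetoxy-4-methoxyphenyl)-7-methoxy-4-oxochroman-3-yl sulfate | CCCC[N+](CCCC)(CCCC)CCCC.COc1cc(OC(C)=O)c2C(=O)[C@@H](OS(=O)(=O)[O-])[C@H](c3ccc(OC)c(OC(C)=O)c3)Oc2c1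
F5 | step 10 | tetrabutylammonium 5-acetoxy-2-(3-acetoxy-4-methoxyphenyl)-2-bromo-7-methoxy-4-oxochroman-3-yl sulfate (mixture at C2, not isolated) | CCCC[N+](CCCC)(CCCC)CCCC.COc1cc(OC(C)=O)c2C(=O)[C@@H](OS(=O)(=O)[O-])C(Br)(c3ccc(OC)c(OC(C)=O)c3)Oc2c1
F6 | step 10 | tetrabutylammonium 5-acetoxy-2-(3-acetoxy-4-methoxyphenyl)-7-methoxy-4-oxo-4H-chromen-3-yl sulfate | CCCC[N+](CCCC)(CCCC)CCCC.COc1cc(OC(C)=O)c2c(=O)c(OS(=O)(=O)[O-])c(-c3ccc(OC)c(OC(C)=O)c3)oc2c1
F0 | step 8 | none | none
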